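**Assumption:** positions use germacrane numbering (C1 = furanone C=O, C3–O–C10 = ether bridge, C6 = lactone O–CH, C8 = tiglate carbon, C11=C13 = exo-methylene, C15 = CH2OH). Compound numbers follow first appearance in the forward route. The route is a paper design and has not been run.

## Retrosynthetic overview

1. Lychnophorolide B ⇐ desilylation and C8–O tigloylation of the 8-hydroxy macrocycle.
2. Ten-membered ring ⇐ C7–C8 bond by a visible-light photoredox/chromium intramolecular Barbier allylation of a 3-(bromomethyl)butenolide onto the C8 aldehyde; this sets C7 and C8 and reveals the α-methylene lactone.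
3. Butenolide ⇐ ring-closing metathesis of the C6 2-(bromomethyl)acrylate; the C6–OH and its vinyl group are released together by zinc fragmentation of an iodomethyl acetonide (C6 bought in D-threitol).
4. Furanone ⇐ Sonogashira coupling (C3–C4) of a (Z)-vinyl iodide with an α′-hydroxy ynone, then 5-endo cyclisation; C10 comes from (S)-lactic acid by Seebach alkylation.
5. Ring order: furanone → butenolide → ten-membered carbocycle.

## Route

**Step 1**
Reactants: 1 (S)-lactic acid; 2 pivaldehyde
Product: 3 (2S,5S)-2-tert-butyl-5-methyl-1,3-dioxolan-4-one (cis)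
Conditions: cat. TsOH, cat. H2SO4, pentane, reflux (Dean–Stark); recrystallise
Reagents that add atoms: pivaldehyde, CC(C)(C)C=O
Why: Acid-catalysed acetalisation (Seebach dioxolanone); the cis acetal centre is set by the lactate centre under thermodynamic/crystallisation control and serves only as a relay.

**Step 2**
Reactants: 3; 4 allyl bromide
Product: 5 (2S,5R)-5-allyl-2-tert-butyl-5-methyl-1,3-dioxolan-4-one
Conditions: LDA, THF, −78 °C; then 4, −78 → −30 °C
Reagents that add atoms: allyl bromide, C=CCBr
Why: Seebach self-regeneration of stereocentres; the enolate is alkylated anti to the tert-butyl group, so allyl replaces H with retention and fixes the C10 quaternary centre as R.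

**Step 3**
Reactants: 5
Product: 6 (2S,5R)-2-tert-butyl-5-(2,2-dimethoxyethyl)-5-methyl-1,3-dioxolan-4-one
Conditions: O3, CH2Cl2/MeOH, −78 °C; Me2S; then HC(OMe)3, cat. PPTS, MeOH, 0 °C → rt (one pot)
Reagents that add atoms: methanol, CO; trimethyl orthoformate, COC(OC)OC (ozone leaves no atom in 6)
Why: Ozonolysis of the only alkene and in situ acetalisation mask the future C8 aldehyde under conditions too mild to open the dioxolanone.

**Step 4**
Reactants: 6; 7 acetylene (as LiC≡CH)
Product: 8 (4R)-4-hydroxy-6,6-dimethoxy-4-methylhex-1-yn-3-one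
Conditions: acetylene, n-BuLi, THF, −78 °C; add 6, −78 °C; AcOH quench at −78 °C, then warm
Reagents that add atoms: acetylene, C#C
Why: Lactone-type mono-addition of a lithium acetylide; the lithium hemiketal should persist at −78 °C and collapse only on quench (losing pivaldehyde) to the α′-hydroxy ynone, leaving C10 untouched.

**Step 5**
Reactants: 9 2,3-O-isopropylidene-D-threitol, [(4R,5R)-2,2-dimethyl-1,3-dioxolane-4,5-diyl]dimethanol
Product: 10 [(4R,5S)-5-(iodomethyl)-2,2-dimethyl-1,3-dioxolan-4-yl]methanol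
Conditions: I2, PPh3, imidazole (0.95 equiv each), THF, 0 °C; recycle unreacted diol
Reagents that add atoms: iodine, II
Why: Garegg–Samuelsson (Appel-type) mono-iodination of a C2-symmetric diol, where either hydroxyl gives the same product; the carbinol carbon that becomes C6 is not touched.

**Step 6**
Reactants: 10; 11 ethyl (triphenylphosphoranylidene)acetate
Product: 12 ethyl (2Z)-2-iodo-3-[(4R,5S)-5-(iodomethyl)-2,2-dimethyl-1,3-dioxolan-4-yl]prop-2-enoate
Conditions: (COCl)2, DMSO, Et3N, CH2Cl2, −78 °C; then Ph3P=C(I)CO2Et (pre-formed from 11, NIS, K2CO3, CH2Cl2, −20 °C), −78 °C → rt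
Reagents that add atoms: ethyl (triphenylphosphoranylidene)acetate, CCOC(=O)C=P(c1ccccc1)(c1ccccc1)c1ccccc1; N-iodosuccinimide, O=C1CCC(=O)N1I
Why: One-pot Swern oxidation/Wittig olefination with the α-iodo stabilised ylide puts the ester trans to the chain, giving the (Z)-α-iodoacrylate and hence the C4=C5 geometry (I, later C3, cis to C6).

**Step 7**
Reactants: 12
Product: 13 (2Z)-2-iodo-3-[(4R,5S)-5-(iodomethyl)-2,2-dimethyl-1,3-dioxolan-4-yl]prop-2-en-1-ol
Conditions: DIBAL-H (2.2 equiv), CH2Cl2, −78 °C
Reagents that add atoms: none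
Why: DIBAL 1,2-reduction of the enoate to the C15 allylic alcohol; vinyl and alkyl iodides survive at −78 °C.

**Step 8**
Reactants: 13
Product: 14 tert-butyl{[(2Z)-2-iodo-3-[(4R,5S)-5-(iodomethyl)-2,2-dimethyl-1,3-dioxolan-4-yl]prop-2-en-1-yl]oxy}diphenylsilane
Conditions: TBDPSCl, imidazole, CH2Cl2, rt
Reagents that add atoms: TBDPSCl, CC(C)(C)[Si](Cl)(c1ccccc1)c1ccccc1
Why: Standard silylation; TBDPS is chosen to survive the later acid steps and come off last.

**Step 9**
Reactants: 14; 8
Product: 15 (2R)-5-{(1Z)-3-[(tert-butyldiphenylsilyl)oxy]-1-[(4R,5S)-5-(iodomethyl)-2,2-dimethyl-1,3-dioxolan-4-yl]prop-1-en-2-yl}-2-(2,2-dimethoxyethyl)-2-methylfuran-3(2H)-one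
Conditions: PdCl2(PPh3)2 (5 mol%), CuI (10 mol%), i-Pr2NEt, THF, rt, degassed; then Et2NH, EtOH, rt (one pot)
Reagents that add atoms: none beyond reactants 14 and 8
Why: Sonogashira coupling forms C3–C4 with retention of alkene geometry, then amine-mediated conjugate addition/5-endo cyclisation of the α′-hydroxy ynone gives the 3(2H)-furanone, with the acetonide keeping O6 from adding to the ynone.

**Step 10**
Reactants: 15
Product: 16 (2R)-5-{(2Z,4S)-1-[(tert-butyldiphenylsilyl)oxy]-4-hydroxyhexa-2,5-dien-2-yl}-2-(2,2-dimethoxyethyl)-2-methylfuran-3(2H)-one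
Conditions: activated Zn dust, NH4Cl, THF/EtOH/H2O, 40 °C (ultrasound); use the product promptly
Reagents that add atoms: none
Why: Zinc-mediated reductive β-elimination of the β-alkoxy iodide (Bernet–Vasella type) expels acetone and unveils the C7 vinyl group and free C6–OH together; C6 is not a reacting centre, so its purchased configuration is kept.

**Step 11**
Reactants: 16; 17 2-(bromomethyl)acrylic acid
Product: 18 (3S,4Z)-6-[(tert-butyldiphenylsilyl)oxy]-5-[(5R)-5-(2,2-dimethoxyethyl)-5-methyl-4-oxo-4,5-dihydrofuran-2-yl]hexa-1,4-dien-3-yl 2-(bromomethyl)prop-2-enoate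
Conditions: DIC, DMAP (5 mol%), CH2Cl2, 0 °C
Reagents that add atoms: 2-(bromomethyl)acrylic acid, C=C(CBr)C(=O)O
Why: Steglich esterification of the secondary allylic alcohol installs C11–C13 and C12, and removes the free C6–OH that could otherwise add to the furanone.

**Step 12**
Reactants: 18
Product: 19 (5R)-3-(bromomethyl)-5-{(1Z)-3-[(tert-butyldiphenylsilyl)oxy]-2-[(5R)-5-(2,2-dimethoxyethyl)-5-methyl-4-oxo-4,5-dihydrofuran-2-yl]prop-1-en-1-yl}furan-2(5H)-one
Conditions: Grubbs II (10 mol%), toluene, 80 °C, 5 mM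
Reagents that add atoms: none
Why: Ring-closing metathesis between the monosubstituted vinyl group and the acrylate closes the butenolide (C7=C11), while the hindered, conjugated C4=C5 and furanone alkenes stay inert.

**Step 13**
Reactants: 19
Product: 20 2-[(2R)-5-{(1Z)-1-[(2R)-4-(bromomethyl)-5-oxo-2,5-dihydrofuran-2-yl]-3-[(tert-butyldiphenylsilyl)oxy]prop-1-en-2-yl}-2-methyl-3-oxo-2,3-dihydrofuran-2-yl]acetaldehyde
Conditions: TFA/H2O (9:1), CH2Cl2, 0 °C; use directly
Reagents that add atoms: water, O
Why: Mild acid hydrolysis of the dimethyl acetal frees the C8 aldehyde; TBDPS ether, allylic bromide, furanone and the base-sensitive butenolide γ-H are all acid-tolerant.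

**Step 14**
Reactants: 20
Product: 21 (6R,7R,8S,10R)-15-O-(tert-butyldiphenylsilyl)-8-O-destigloyl-lychnophorolide B (8-hydroxy macrocycle with the α-methylene-γ-lactone)
Conditions: [Ru(bpy)3](PF6)2 (2 mol%), CrCl3·3THF (15 mol%), Hantzsch ester (1.5 equiv), 2,6-lutidine (2 equiv), degassed THF, slow addition of 20 to 2 mM, 455 nm LEDs, 20 °C
Reagents that add atoms: none
Why: Proposed new method: a visible-light photoredox/chromium dual-catalytic intramolecular Barbier (Nozaki–Hiyama) macrocyclisation, in which Ru(I) (from reductive quenching of Ru(II)* by Hantzsch ester) regenerates Cr(II), Cr(II) converts the activated allylic bromide via its allyl radical into an allyl–Cr(III) species, and this adds SE2′ through C7 to the tethered aldehyde in a Zimmerman–Traxler chair (aldehyde chain equatorial, attack anti to the C6 substituent) to give the trans-lactone and the anti 7R,8S pair, with lutidinium releasing the Cr(III) alkoxide; the closest known reactions are intermolecular photoredox Cr- or Ti-catalysed Barbier allylations of aldehydes with allyl bromides and thermal stoichiometric CrCl2 macrocyclisations, and a light-driven catalytic ring closure of a 3-(bromomethyl)butenolide onto an aldehyde has not been shown.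

**Step 15**
Reactants: 21; 22 tigloyl chloride
Product: 23 15-O-(tert-butyldiphenylsilyl)lychnophorolide B
Conditions: 22, pyridine, DMAP (cat.), CH2Cl2, 0 °C → rt
Reagents that add atoms: tigloyl chloride, C/C=C(\C)C(=O)Cl
Why: DMAP-catalysed acylation of the C8 alcohol with the stable (E)-acid chloride, done promptly so the free 8-OH cannot translactonise to the 8,12-olide.

**Step 16**
Reactants: 23
Product: 24 lychnophorolide B
Conditions: HF·pyridine, pyridine, THF, 0 °C → rt
Reagents that add atoms: none
Why: Buffered fluoride desilylation of the primary allylic TBDPS ether, which leaves the α-methylene lactone, furanone and tiglate intact.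

## Compound list

1 | (S)-lactic acid | C[C@H](O)C(=O)O | starting material
2 | pivaldehyde | CC(C)(C)C=O | starting material
3 | (2S,5S)-2-tert-butyl-5-methyl-1,3-dioxolan-4-one | C[C@@H]1O[C@H](C(C)(C)C)OC1=O | intermediate
4 | allyl bromide | C=CCBr | starting material
5 | (2S,5R)-5-allyl-2-tert-butyl-5-methyl-1,3-dioxolan-4-one | C[C@]1(CC=C)O[C@H](C(C)(C)C)OC1=O | intermediate
6 | (2S,5R)-2-tert-butyl-5-(2,2-dimethoxyethyl)-5-methyl-1,3-dioxolan-4-one | C[C@]1(CC(OC)OC)O[C@H](C(C)(C)C)OC1=O | intermediate
7 | acetylene | C#C | starting material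
8 | (4R)-4-hydroxy-6,6-dimethoxy-4-methylhex-1-yn-3-one | C#CC(=O)[C@](C)(O)CC(OC)OC | intermediate
9 | 2,3-O-isopropylidene-D-threitol, [(4R,5R)-2,2-dimethyl-1,3-dioxolane-4,5-diyl]dimethanol | CC1(C)O[C@H](CO)[C@@H](CO)O1 | starting material
10 | [(4R,5S)-5-(iodomethyl)-2,2-dimethyl-1,3-dioxolan-4-yl]methanol | CC1(C)O[C@H](CO)[C@@H](CI)O1 | intermediate
11 | ethyl (triphenylphosphoranylidene)acetate | CCOC(=O)C=P(c1ccccc1)(c1ccccc1)c1ccccc1 | starting material
12 | ethyl (2Z)-2-iodo-3-[(4R,5S)-5-(iodomethyl)-2,2-dimethyl-1,3-dioxolan-4-yl]prop-2-enoate | CCOC(=O)/C(I)=C/[C@H]1OC(C)(C)O[C@@H]1CI | intermediate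
13 | (2Z)-2-iodo-3-[(4R,5S)-5-(iodomethyl)-2,2-dimethyl-1,3-dioxolan-4-yl]prop-2-en-1-ol | OC/C(I)=C/[C@H]1OC(C)(C)O[C@@H]1CI | intermediate
14 | TBDPS ether of 13 | CC(C)(C)[Si](c1ccccc1)(c1ccccc1)OC/C(I)=C/[C@H]1OC(C)(C)O[C@@H]1CI | intermediate
15 | (2R)-5-{(1Z)-3-(TBDPS-oxy)-1-[(4R,5S)-5-(iodomethyl)-2,2-dimethyl-1,3-dioxolan-4-yl]prop-1-en-2-yl}-2-(2,2-dimethoxyethyl)-2-methylfuran-3(2H)-one | COC(OC)C[C@@]1(C)OC(/C(CO[Si](c3ccccc3)(c4ccccc4)C(C)(C)C)=C\[C@H]2OC(C)(C)O[C@@H]2CI)=CC1=O | intermediate
16 | (2R)-5-{(2Z,4S)-1-(TBDPS-oxy)-4-hydroxyhexa-2,5-dien-2-yl}-2-(2,2-dimethoxyethyl)-2-methylfuran-3(2H)-one | COC(OC)C[C@@]1(C)OC(/C(CO[Si](c3ccccc3)(c4ccccc4)C(C)(C)C)=C\[C@@H](O)C=C)=CC1=O | intermediate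
17 | 2-(bromomethyl)acrylic acid | C=C(CBr)C(=O)O | starting material
18 | 2-(bromomethyl)acrylate ester of 16 | COC(OC)C[C@@]1(C)OC(/C(CO[Si](c3ccccc3)(c4ccccc4)C(C)(C)C)=C\[C@@H](OC(=O)C(=C)CBr)C=C)=CC1=O | intermediate
19 | (5R)-3-(bromomethyl)-5-{(1Z)-3-(TBDPS-oxy)-2-[(5R)-5-(2,2-dimethoxyethyl)-5-methyl-4-oxo-4,5-dihydrofuran-2-yl]prop-1-en-1-yl}furan-2(5H)-one | COC(OC)C[C@@]1(C)OC(/C(CO[Si](c3ccccc3)(c4ccccc4)C(C)(C)C)=C\[C@H]2OC(=O)C(CBr)=C2)=CC1=O | intermediate
20 | aldehyde from 19 (C8 = CHO) | O=CC[C@@]1(C)OC(/C(CO[Si](c3ccccc3)(c4ccccc4)C(C)(C)C)=C\[C@H]2OC(=O)C(CBr)=C2)=CC1=O | intermediate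
21 | 15-O-TBDPS-8-O-destigloyl-lychnophorolide B | C=C1C(=O)O[C@@H]2/C=C(/CO[Si](c4ccccc4)(c5ccccc5)C(C)(C)C)C3=CC(=O)[C@@](C)(C[C@H](O)[C@@H]12)O3 | intermediate
22 | tigloyl chloride, (E)-2-methylbut-2-enoyl chloride | C/C=C(\C)C(=O)Cl | starting material
23 | 15-O-TBDPS-lychnophorolide B | C=C1C(=O)O[C@@H]2/C=C(/CO[Si](c4ccccc4)(c5ccccc5)C(C)(C)C)C3=CC(=O)[C@@](C)(C[C@H](OC(=O)/C(C)=C/C)[C@@H]12)O3 | intermediate
24 | lychnophorolide B | C=C1C(=O)O[C@@H]2/C=C(/CO)C3=CC(=O)[C@@](C)(C[C@H](OC(=O)/C(C)=C/C)[C@@H]12)O3 | target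

## Summary

**Total steps:** 16.
**Longest linear sequence:** 12 (steps 5–16 from 9; the lactic acid branch, steps 1–4 then 9–16, is also 12).

**Three steps most likely to fail**

1. **Step 14, the proposed photoredox/Cr Barbier macrocyclisation.** Risks are reduction of the allyl radical before chromium capture, oligomerisation, and sensitisation of the dienone. Fallback (known chemistry, different nucleophile): convert bromide 19 to the α-(pinacolborylmethyl)butenolide by Pd- or Cu-catalysed borylation with B2pin2, cleave the acetal, and close the ring by Lewis-acid-promoted intramolecular allylboration of the 2-alkoxycarbonyl-allylboronate type, which uses the same closed chair and should give the same anti product. The thermal stoichiometric CrCl2 Nozaki–Hiyama cyclisation of 20 is the simplest check before that.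

2. **Step 9, Sonogashira coupling of the electrophilic terminal α′-hydroxy ynone with in situ cyclisation.** Risks are amine addition, oligomerisation or Glaser coupling of 8. Fallback: couple 14 with the non-electrophilic propargylic alcohol (C1 at carbinol level, from reduction of 8), then oxidise with MnO2 to the internal ynone and cyclise with Au(I).

3. **Step 12, ring-closing metathesis to the bromomethyl butenolide on an advanced intermediate.** Fallback: build the lactone before the coupling. Fragment 14 with zinc, esterify with 2-[(triethylsilyloxy)methyl]acrylic acid and run the metathesis on that simple iodide; then do the Sonogashira/furanone sequence, remove the TES group and brominate (CBr4/PPh3) to reach 19.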